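**Retrosynthetic overview** (halimane numbering: ring A = C1–C5, C10; ring B = C5–C10; C18 = ester carbon on C4)
1. The enabling feature is the γ,δ-unsaturated ester C18(=O)–C4–C5–C10=C1 in ring A, a Claisen retron. C4 and C1 sit 1,4 across ring A, bridged by C3–C2, so the ester oxygen can be tied back to C1 as a δ-lactone.
2. Ring A is therefore made last, by Ireland–Claisen ring contraction of the (1R)-δ-lactone 19. This one operation forms C4–C5, the quaternary C4 and the C5 stereocentre, the C1=C10 alkene and the C18 carboxyl.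
3. Lactone 19 comes from enal 13 by asymmetric allylation, methacryloylation, ring-closing metathesis and conjugate reduction. Enal 13 comes from the ring-B ketone 10 by a Shapiro reaction.
4. Ring B is bought as 2-methylcyclohexenone. Asymmetric conjugate methylation sets C8, a Mukaiyama–Michael addition to a glyceraldehyde-derived vinyl ketone sets quaternary C9 and brings C14, and chelation-controlled MeMgBr addition sets C13.
5. Ring order: ring B, then the temporary lactone ring, then ring A (lactone ring excised). End game: methyl ester, deprotection, selective 14-O-acetylation.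

Key step: step 13

Remark: aldehyde 4 and (+)-Ipc2B(allyl) are taken as purchasable. In step 1 the phosphoramidite antipode that gives the 8R centre is used.

**Step 1**
Reactants: 1 2-methylcyclohex-2-en-1-one
Product: 3 {[(3R)-2,3-dimethylcyclohex-1-en-1-yl]oxy}trimethylsilane, via dimethylaluminium enolate 2 (not isolated)
Conditions: Me3Al (1.4 equiv), copper thiophene-2-carboxylate Cu(O2CC4H3S) (2 mol %), binaphthol/bis(1-phenylethyl)amine phosphoramidite (4 mol %), Et2O, −30 °C; then TMSOTf, −30 to 0 °C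
Reagents that add atoms: trimethylaluminium C[Al](C)C; trimethylsilyl triflate C[Si](C)(C)OS(=O)(=O)C(F)(F)F
Why: Copper-catalysed asymmetric conjugate addition, in which the ligand selects the enone face and sets C8 as R, followed by O-silylation that stores the regiodefined tetrasubstituted enolate.

**Step 2**
Reactants: 4 (R)-2,2-dimethyl-1,3-dioxolane-4-carbaldehyde
Product: 5 1-[(4R)-2,2-dimethyl-1,3-dioxolan-4-yl]prop-2-en-1-ol (both carbinol epimers)
Conditions: CH2=CHMgBr, THF, −78 °C; then H2O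
Reagents that add atoms: vinylmagnesium bromide C=C[Mg]Br
Why: Grignard 1,2-addition to the aldehyde; the new carbinol centre is irrelevant because it is oxidised in step 3, and C14 comes unchanged from the chiral pool.

**Step 3**
Reactants: 5 1-[(4R)-2,2-dimethyl-1,3-dioxolan-4-yl]prop-2-en-1-ol
Product: 6 1-[(4R)-2,2-dimethyl-1,3-dioxolan-4-yl]prop-2-en-1-one
Conditions: Dess–Martin periodinane, CH2Cl2, 0 °C to rt; used at once
Reagents that add atoms: none
Why: Dess–Martin oxidation of the allylic alcohol under near-neutral conditions, which should leave the α-alkoxy centre C14 unepimerised.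

**Step 4**
Reactants: 3 {[(3R)-2,3-dimethylcyclohex-1-en-1-yl]oxy}trimethylsilane; 6 1-[(4R)-2,2-dimethyl-1,3-dioxolan-4-yl]prop-2-en-1-one
Product: 8 (2S,3R)-2-{3-[(4R)-2,2-dimethyl-1,3-dioxolan-4-yl]-3-oxopropyl}-2,3-dimethylcyclohexan-1-one, via silyl enol ether adduct 7 (not isolated)
Conditions: Tf2NH (3 mol %), CH2Cl2, −78 °C; then 1 M aq. HCl–THF, 0 °C, brief
Reagents that add atoms: none
Why: Mukaiyama–Michael addition; A(1,2) strain holds the C8 methyl pseudoaxial, so the vinyl ketone is attacked on the opposite face and C9 forms as S with its methyl cis to the C8 methyl.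

**Step 5**
Reactants: 8 (2S,3R)-2-{3-[(4R)-2,2-dimethyl-1,3-dioxolan-4-yl]-3-oxopropyl}-2,3-dimethylcyclohexan-1-one
Product: 9 (2S,3R)-2-{(3S)-3-[(4R)-2,2-dimethyl-1,3-dioxolan-4-yl]-3-hydroxybutyl}-2,3-dimethylcyclohexan-1-one
Conditions: MeMgBr (1.2 equiv), CH2Cl2–Et2O, −78 °C; then H2O
Reagents that add atoms: methylmagnesium bromide C[Mg]Br
Why: Cram-chelate Grignard addition; magnesium bridges the C13 carbonyl and the α-oxygen on C14, methyl attacks anti to C15 to set 13S, and the α-quaternary C10 ketone is too hindered to compete at −78 °C.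

**Step 6**
Reactants: 9 (2S,3R)-2-{(3S)-3-[(4R)-2,2-dimethyl-1,3-dioxolan-4-yl]-3-hydroxybutyl}-2,3-dimethylcyclohexan-1-one
Product: 10 (2S,3R)-2-{(3S)-3-[(4R)-2,2-dimethyl-1,3-dioxolan-4-yl]-3-(triethylsilyloxy)butyl}-2,3-dimethylcyclohexan-1-one
Conditions: Et3SiOTf, 2,6-lutidine, CH2Cl2, −78 to 0 °C
Reagents that add atoms: triethylsilyl triflate CC[Si](CC)(CC)OS(=O)(=O)C(F)(F)F
Why: Silyl triflate silylation of the tertiary alcohol, which removes the acidic proton before the organolithium steps and blocks hemiketal formation with C10.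

**Step 7**
Reactants: 10 (2S,3R)-2-{(3S)-3-[(4R)-2,2-dimethyl-1,3-dioxolan-4-yl]-3-(triethylsilyloxy)butyl}-2,3-dimethylcyclohexan-1-one
Product: 11 (E)-2,4,6-triisopropylbenzenesulfonylhydrazone of ketone 10
Conditions: 2,4,6-iPr3C6H2SO2NHNH2, THF, rt
Reagents that add atoms: 2,4,6-triisopropylbenzenesulfonohydrazide CC(C)c1cc(C(C)C)c(S(=O)(=O)NN)c(C(C)C)c1
Why: Hydrazone condensation; the sulfonamide nitrogen settles syn to the C5 methylene and away from quaternary C9, the geometry needed for the Shapiro deprotonation.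

**Step 8**
Reactants: 11 (E)-2,4,6-triisopropylbenzenesulfonylhydrazone of ketone 10
Product: 13 (5R,6S)-6-{(3S)-3-[(4R)-2,2-dimethyl-1,3-dioxolan-4-yl]-3-(triethylsilyloxy)butyl}-5,6-dimethylcyclohex-1-ene-1-carbaldehyde, via vinyllithium 12 (not isolated)
Conditions: n-BuLi (2.2 equiv), THF, −78 to 0 °C; then DMF, −78 °C to rt; aqueous work-up
Reagents that add atoms: N,N-dimethylformamide CN(C)C=O
Why: Shapiro reaction; only C5 carries α-hydrogens, so the C5=C10 vinyllithium is regiodefined, and formylation with DMF installs C1.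

**Step 9**
Reactants: 13 (5R,6S)-6-{(3S)-3-[(4R)-2,2-dimethyl-1,3-dioxolan-4-yl]-3-(triethylsilyloxy)butyl}-5,6-dimethylcyclohex-1-ene-1-carbaldehyde
Product: 15 (1R)-1-[(5R,6S)-6-{(3S)-3-[(4R)-2,2-dimethyl-1,3-dioxolan-4-yl]-3-(triethylsilyloxy)butyl}-5,6-dimethylcyclohex-1-en-1-yl]but-3-en-1-ol, via diisopinocampheylborinate 14 (not isolated)
Conditions: (+)-Ipc2B(allyl) (antipode derived from (−)-α-pinene), Et2O, −78 °C; then NaOH, H2O2, 0 °C
Reagents that add atoms: (+)-B-allyldiisopinocampheylborane C=CCB([C@H]1C[C@H]2C[C@@H]([C@@H]1C)C2(C)C)[C@H]3C[C@H]4C[C@@H]([C@@H]3C)C4(C)C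
Why: Brown allylboration through a closed chair transition state is reagent-controlled; this antipode should add allyl to the Re face of the formyl group and set C1 as R, the centre that steers step 13.

**Step 10**
Reactants: 15 the (1R)-homoallylic alcohol
Product: 16 2-methylprop-2-enoate (methacrylate) ester of alcohol 15
Conditions: CH2=C(Me)COCl, Et3N, DMAP (cat.), CH2Cl2, 0 °C
Reagents that add atoms: methacryloyl chloride C=C(C)C(Cl)=O
Why: DMAP-catalysed acylation of the only free hydroxyl; it brings in C18, C4 and the C4 methyl without touching C1.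

**Step 11**
Reactants: 16 methacrylate ester of alcohol 15
Product: 17 (6R)-6-[(5R,6S)-6-{(3S)-3-[(4R)-2,2-dimethyl-1,3-dioxolan-4-yl]-3-(triethylsilyloxy)butyl}-5,6-dimethylcyclohex-1-en-1-yl]-3-methyl-5,6-dihydro-2H-pyran-2-one
Conditions: second-generation Grubbs catalyst RuCl2(=CHPh)(PCy3)(H2IMes) (5 mol %), CH2Cl2, 40 °C
Reagents that add atoms: none
Why: Ring-closing metathesis of the allyl and methacrylate alkenes gives the six-membered unsaturated lactone; the hindered trisubstituted C5=C10 alkene should not take part.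

**Step 12**
Reactants: 17 the (6R)-3-methyl-5,6-dihydro-2H-pyran-2-one
Product: 19 (3RS,6R)-6-[(5R,6S)-6-{(3S)-3-[(4R)-2,2-dimethyl-1,3-dioxolan-4-yl]-3-(triethylsilyloxy)butyl}-5,6-dimethylcyclohex-1-en-1-yl]-3-methyltetrahydro-2H-pyran-2-one, via dimethylphenylsilyl ketene acetal 18 (not isolated)
Conditions: Stryker's reagent [(Ph3P)CuH]6 (5 mol % Cu), PhMe2SiH, toluene, rt; then aq. NH4Cl
Reagents that add atoms: none
Why: Copper hydride 1,4-reduction (conjugate hydrosilylation) touches only the conjugated C3=C4 bond; C4 forms as an epimer mixture, which is irrelevant because C4 is planarised in step 13.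

**Step 13**
Reactants: 19 the (6R)-3-methyl δ-lactone
Product: 22 (1S,5S,6R,8aR)-5-{(3S)-3-[(4R)-2,2-dimethyl-1,3-dioxolan-4-yl]-3-(triethylsilyloxy)butyl}-1,5,6-trimethyl-1,2,3,5,6,7,8,8a-octahydronaphthalene-1-carboxylic acid, via trimethylsilyl ketene acetal 20 (not isolated), via trimethylsilyl ester 21 (not isolated)
Conditions: LDA (1.2 equiv), TMSCl–Et3N (in situ), THF, −78 °C; then toluene, 105 °C; then H2O, dilute citric acid
Reagents that add atoms: none
Why: LDA enolises the lactone (both C4 epimers converge) and TMSCl traps the cyclic ketene acetal 20, whose O–C18=C4 and C1–C10=C5 array undergoes a concerted [3,3]-sigmatropic shift on heating, breaking O–C1 and forming C4–C5 to give silyl ester 21 and acid 22 on hydrolysis. The closest known reaction type is the Ireland–Claisen ring contraction of silyl ketene acetals of δ-lactones that carry an exocyclic alkenyl group on the carbinol carbon, which gives cyclohex-3-enecarboxylic acids (the same topology as the dioxanone-to-dihydropyran Claisen). Ring A (C1–C5, C10) closes by C4–C5 bond formation inside a bicyclo[2.2.2]octane-like boat transition state that the C3–C2 tether between C4 and C1 enforces, while the lactone ring is excised. C5 is set as R by suprafacial 1,3-chirality transfer from C1 (R): C4 bonds to the ring-B face from which oxygen leaves C1, putting H-5 cis to the C9 methyl. C4 is set as S because the ring-fixed enolate geometry and the boat place C18 over C10 and the C4 methyl over C6, so the carboxyl ends trans to H-5. The only selectivity needed is the face of ring B, and it is secured by the C1 centre from step 9 and not by the weak bias of C9; the alkene can only end at C1=C10, and cold in situ silylation with a small silyl group limits ketene extrusion and C-silylation.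

**Step 14**
Reactants: 22 the octahydronaphthalene-1-carboxylic acid
Product: 23 methyl (1S,5S,6R,8aR)-5-{(3S)-3-[(4R)-2,2-dimethyl-1,3-dioxolan-4-yl]-3-(triethylsilyloxy)butyl}-1,5,6-trimethyl-1,2,3,5,6,7,8,8a-octahydronaphthalene-1-carboxylate
Conditions: MeI, K2CO3, DMF, rt
Reagents that add atoms: iodomethane CI
Why: Carboxylate O-alkylation (SN2 at methyl) is insensitive to the hindrance at quaternary C4 and leaves all stereocentres alone.

**Step 15**
Reactants: 23 the protected methyl ester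
Product: 24 methyl (1S,5S,6R,8aR)-5-[(3S,4R)-3,4,5-trihydroxy-3-methylpentyl]-1,5,6-trimethyl-1,2,3,5,6,7,8,8a-octahydronaphthalene-1-carboxylate
Conditions: AcOH–H2O–THF (3:1:1), 45 °C
Reagents that add atoms: none
Why: Mild acid hydrolysis removes the acetonide and the triethylsilyl ether together; the conditions are too weak to dehydrate the tertiary alcohol or move the C1=C10 alkene.

**Step 16**
Reactants: 24 the 13,14,15-triol
Product: 26 methyl (1S,5S,6R,8aR)-5-[(3S,4R)-4-acetoxy-3,5-dihydroxy-3-methylpentyl]-1,5,6-trimethyl-1,2,3,5,6,7,8,8a-octahydronaphthalene-1-carboxylate (CNP0210069.1), via cyclic orthoacetate 25 (not isolated)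
Conditions: MeC(OMe)3, PPTS (cat.), CH2Cl2, rt; then AcOH–H2O (4:1), 0 °C
Reagents that add atoms: trimethyl orthoacetate COC(C)(OC)OC; water O
Why: Orthoester-mediated monoacylation of a vicinal diol; the five-membered orthoacetate forms across O14/O15 (the tertiary C13 hydroxyl should not compete) and kinetic acid hydrolysis opens it to the ester of the more hindered secondary oxygen, leaving O15–H free.

**Compound list**
1 | 2-methylcyclohex-2-en-1-one | CC1=CCCCC1=O | starting material
2 | dimethylaluminium (3R)-2,3-dimethylcyclohex-1-en-1-olate (not isolated) | C[C@@H]1CCCC(O[Al](C)C)=C1C | intermediate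
3 | {[(3R)-2,3-dimethylcyclohex-1-en-1-yl]oxy}trimethylsilane | C[C@@H]1CCCC(O[Si](C)(C)C)=C1C | intermediate
4 | (R)-2,2-dimethyl-1,3-dioxolane-4-carbaldehyde | O=C[C@H]1COC(C)(C)O1 | starting material
5 | 1-[(4R)-2,2-dimethyl-1,3-dioxolan-4-yl]prop-2-en-1-ol (carbinol epimers) | C=CC(O)[C@H]1COC(C)(C)O1 | intermediate
6 | 1-[(4R)-2,2-dimethyl-1,3-dioxolan-4-yl]prop-2-en-1-one | C=CC(=O)[C@H]1COC(C)(C)O1 | intermediate
7 | trimethylsilyl enol ether of the Michael adduct (not isolated, enol ether geometry undefined) | O=C1CCC[C@@H](C)[C@]1(C)CC=C(O[Si](C)(C)C)[C@H]2COC(C)(C)O2 | intermediate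
8 | (2S,3R)-2-{3-[(4R)-2,2-dimethyl-1,3-dioxolan-4-yl]-3-oxopropyl}-2,3-dimethylcyclohexan-1-one | O=C1CCC[C@@H](C)[C@]1(C)CCC(=O)[C@H]2COC(C)(C)O2 | intermediate
9 | (2S,3R)-2-{(3S)-3-[(4R)-2,2-dimethyl-1,3-dioxolan-4-yl]-3-hydroxybutyl}-2,3-dimethylcyclohexan-1-one | O=C1CCC[C@@H](C)[C@]1(C)CC[C@](C)(O)[C@H]2COC(C)(C)O2 | intermediate
10 | (2S,3R)-2-{(3S)-3-[(4R)-2,2-dimethyl-1,3-dioxolan-4-yl]-3-(triethylsilyloxy)butyl}-2,3-dimethylcyclohexan-1-one | O=C1CCC[C@@H](C)[C@]1(C)CC[C@](C)(O[Si](CC)(CC)CC)[C@H]2COC(C)(C)O2 | intermediate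
11 | (E)-2,4,6-triisopropylbenzenesulfonylhydrazone of ketone 10 | CC(C)c1cc(C(C)C)c(c(C(C)C)c1)S(=O)(=O)N/N=C2\CCC[C@@H](C)[C@]2(C)CC[C@](C)(O[Si](CC)(CC)CC)[C@H]3COC(C)(C)O3 | intermediate
12 | C10 vinyllithium of ring B (not isolated) | [Li]C1=CCC[C@@H](C)[C@]1(C)CC[C@](C)(O[Si](CC)(CC)CC)[C@H]2COC(C)(C)O2 | intermediate
13 | (5R,6S)-6-{(3S)-3-[(4R)-2,2-dimethyl-1,3-dioxolan-4-yl]-3-(triethylsilyloxy)butyl}-5,6-dimethylcyclohex-1-ene-1-carbaldehyde | O=CC1=CCC[C@@H](C)[C@]1(C)CC[C@](C)(O[Si](CC)(CC)CC)[C@H]2COC(C)(C)O2 | intermediate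
14 | diisopinocampheylborinate of alcohol 15 (not isolated) | C=CC[C@@H](OB([C@H]3C[C@H]4C[C@@H]([C@@H]3C)C4(C)C)[C@H]5C[C@H]6C[C@@H]([C@@H]5C)C6(C)C)C1=CCC[C@@H](C)[C@]1(C)CC[C@](C)(O[Si](CC)(CC)CC)[C@H]2COC(C)(C)O2 | intermediate
15 | (1R)-1-[(5R,6S)-6-{(3S)-3-[(4R)-2,2-dimethyl-1,3-dioxolan-4-yl]-3-(triethylsilyloxy)butyl}-5,6-dimethylcyclohex-1-en-1-yl]but-3-en-1-ol | C=CC[C@@H](O)C1=CCC[C@@H](C)[C@]1(C)CC[C@](C)(O[Si](CC)(CC)CC)[C@H]2COC(C)(C)O2 | intermediate
16 | methacrylate ester of alcohol 15 | C=CC[C@@H](OC(=O)C(C)=C)C1=CCC[C@@H](C)[C@]1(C)CC[C@](C)(O[Si](CC)(CC)CC)[C@H]2COC(C)(C)O2 | intermediate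
17 | (6R)-6-[ring-B cyclohexenyl]-3-methyl-5,6-dihydro-2H-pyran-2-one | CC1=CC[C@@H](OC1=O)C2=CCC[C@@H](C)[C@]2(C)CC[C@](C)(O[Si](CC)(CC)CC)[C@H]3COC(C)(C)O3 | intermediate
18 | dimethylphenylsilyl ketene acetal of lactone 19 (not isolated) | CC1=C(O[Si](C)(C)c2ccccc2)O[C@H](CC1)C3=CCC[C@@H](C)[C@]3(C)CC[C@](C)(O[Si](CC)(CC)CC)[C@H]4COC(C)(C)O4 | intermediate
19 | (3RS,6R)-6-[ring-B cyclohexenyl]-3-methyltetrahydro-2H-pyran-2-one (C4 epimers) | CC1CC[C@@H](OC1=O)C2=CCC[C@@H](C)[C@]2(C)CC[C@](C)(O[Si](CC)(CC)CC)[C@H]3COC(C)(C)O3 | intermediate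
20 | trimethylsilyl ketene acetal of lactone 19 (not isolated) | CC1=C(O[Si](C)(C)C)O[C@H](CC1)C2=CCC[C@@H](C)[C@]2(C)CC[C@](C)(O[Si](CC)(CC)CC)[C@H]3COC(C)(C)O3 | intermediate
21 | trimethylsilyl ester of acid 22 (not isolated) | C[Si](C)(C)OC(=O)[C@@]1(C)CCC=C2[C@H]1CC[C@@H](C)[C@]2(C)CC[C@](C)(O[Si](CC)(CC)CC)[C@H]3COC(C)(C)O3 | intermediate
22 | (1S,5S,6R,8aR)-5-{(3S)-3-[(4R)-2,2-dimethyl-1,3-dioxolan-4-yl]-3-(triethylsilyloxy)butyl}-1,5,6-trimethyl-1,2,3,5,6,7,8,8a-octahydronaphthalene-1-carboxylic acid | OC(=O)[C@@]1(C)CCC=C2[C@H]1CC[C@@H](C)[C@]2(C)CC[C@](C)(O[Si](CC)(CC)CC)[C@H]3COC(C)(C)O3 | intermediate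
23 | methyl ester of acid 22 | COC(=O)[C@@]1(C)CCC=C2[C@H]1CC[C@@H](C)[C@]2(C)CC[C@](C)(O[Si](CC)(CC)CC)[C@H]3COC(C)(C)O3 | intermediate
24 | methyl (1S,5S,6R,8aR)-5-[(3S,4R)-3,4,5-trihydroxy-3-methylpentyl]-1,5,6-trimethyl-1,2,3,5,6,7,8,8a-octahydronaphthalene-1-carboxylate | COC(=O)[C@@]1(C)CCC=C2[C@H]1CC[C@@H](C)[C@]2(C)CC[C@](C)(O)[C@@H](CO)O | intermediate
25 | 14,15-cyclic methyl orthoacetate of triol 24 (not isolated, orthoester epimers) | COC(=O)[C@@]1(C)CCC=C2[C@H]1CC[C@@H](C)[C@]2(C)CC[C@](C)(O)[C@H]3COC(C)(OC)O3 | intermediate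
26 | methyl (1S,5S,6R,8aR)-5-[(3S,4R)-4-acetoxy-3,5-dihydroxy-3-methylpentyl]-1,5,6-trimethyl-1,2,3,5,6,7,8,8a-octahydronaphthalene-1-carboxylate (CNP0210069.1) | COC(=O)[C@@]1(C)CCC=C2[C@H]1CC[C@@H](C)[C@]2(C)CC[C@](C)(O)[C@@H](CO)OC(C)=O | target

**Step count**
Total: 16 steps. Longest linear sequence: 15 steps (4 to 26, steps 2–16); the branch from 1 joins at step 4.

**Three steps most likely to fail**

Step 13 (key step). The boat transition state is congested next to quaternary C9 and may rearrange slowly, and the lactone enolate may fragment to a ketene or be C-silylated before it rearranges.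

Step 4. The sensitive vinyl ketone may polymerise under the acid catalyst, the acetonide may be cleaved or C14 epimerised, and attack anti to the C8 methyl may be incomplete. The fallback replaces the Lewis-acid pathway by an anionic Michael addition to an α-silyl vinyl ketone and sets out from 3 and 4. Aldehyde 4 and (1-(trimethylsilyl)vinyl)magnesium bromide (THF, −78 °C) give 1-[(4R)-2,2-dimethyl-1,3-dioxolan-4-yl]-2-(trimethylsilyl)prop-2-en-1-ol F1. Dess–Martin oxidation gives the α-silyl enone F2. Silyl enol ether 3 with MeLi (THF, 0 °C) gives the lithium enolate F3, which adds to F2 at −78 °C; the silyl group stabilises the adduct anion and blocks polymerisation, giving α-silyl ketone F4. Buffered fluoride (TBAF–AcOH, THF, 0 °C) removes the silyl group and returns diketone 8.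

Step 16. Opening of the orthoester may not favour the secondary oxygen enough, and the acetyl group may migrate from O14 to the primary O15 during isolation. The fallback is a protection sequence that sets out from triol 24. TBSCl and imidazole (CH2Cl2, 0 °C) silylate only the primary hydroxyl to give the 15-O-TBS ether F5. Ac2O, DMAP and pyridine acetylate the secondary hydroxyl (the tertiary one is inert) to give the 14-O-acetyl-15-O-TBS compound F6. HF·pyridine (THF–pyridine, 0 °C) removes the silyl group under acidic, non-migrating conditions and gives target 26.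

**Further compounds**
F1 | step 4 | 1-[(4R)-2,2-dimethyl-1,3-dioxolan-4-yl]-2-(trimethylsilyl)prop-2-en-1-ol | C=C([Si](C)(C)C)C(O)[C@H]1COC(C)(C)O1
F2 | step 4 | 1-[(4R)-2,2-dimethyl-1,3-dioxolan-4-yl]-2-(trimethylsilyl)prop-2-en-1-one | C=C([Si](C)(C)C)C(=O)[C@H]1COC(C)(C)O1
F3 | step 4 | lithium (3R)-2,3-dimethylcyclohex-1-en-1-olate | C[C@@H]1CCCC(O[Li])=C1C
F4 | step 4 | (2S,3R)-2-{3-[(4R)-2,2-dimethyl-1,3-dioxolan-4-yl]-3-oxo-2-(trimethylsilyl)propyl}-2,3-dimethylcyclohexan-1-one | O=C1CCC[C@@H](C)[C@]1(C)CC([Si](C)(C)C)C(=O)[C@H]2COC(C)(C)O2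
F5 | step 16 | methyl (1S,5S,6R,8aR)-5-[(3S,4R)-5-(tert-butyldimethylsilyloxy)-3,4-dihydroxy-3-methylpentyl]-1,5,6-trimethyl-1,2,3,5,6,7,8,8a-octahydronaphthalene-1-carboxylate | COC(=O)[C@@]1(C)CCC=C2[C@H]1CC[C@@H](C)[C@]2(C)CC[C@](C)(O)[C@@H](CO[Si](C)(C)C(C)(C)C)O
F6 | step 16 | methyl (1S,5S,6R,8aR)-5-[(3S,4R)-4-acetoxy-5-(tert-butyldimethylsilyloxy)-3-hydroxy-3-methylpentyl]-1,5,6-trimethyl-1,2,3,5,6,7,8,8a-octahydronaphthalene-1-carboxylate | COC(=O)[C@@]1(C)CCC=C2[C@H]1CC[C@@H](C)[C@]2(C)CC[C@](C)(O)[C@@H](CO[Si](C)(C)C(C)(C)C)OC(C)=O
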